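## Structural features

The target 30 is numbered as a 2,3-dihydro-1-benzofuran: O1, C2, C3 and the fusion carbons C3a and C7a form the dihydrofuran ring C, and C3a, C4, C5, C6, C7 and C7a form the benzo ring A. Ring B, a 4-hydroxy-3,5-dimethoxyphenyl group, sits on C2; C3 carries a hydroxymethyl group, C7 a methoxy group and C5 an (E)-3-hydroxyprop-1-enyl chain. The only stereocentres, C2 (S) and C3 (R), are adjacent ring atoms, and the C2 aryl group and the C3 hydroxymethyl group are trans. The fragile parts are the cinnamyl-type allylic alcohol (sensitive to acid, hydrogenation and oxidants), the free electron-rich phenol, and the C2–O1 bond, a benzylic aryl ether para to the ring B hydroxyl that can open through a quinone methide in base or a benzylic cation in acid. C3 has no activating group in the target, so the trans relationship cannot be repaired by late epimerisation and has to be built in. The real difficulty is to fix C2 and C3 in one absolute sense, close ring C without disturbing them, and end with ring A carrying two different oxygen substituents side by side. The plan uses exactly that last feature: O1 on C7a and the methoxy oxygen on C7 are ortho neighbours next to C3a, the pattern left when an aryne across C7–C7a accepts an oxygen nucleophile tethered through C3a at C7a and an electrophile at C7.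

## Logic of the disconnections

**30 to 29.** The two O–Si bonds are the last to be made free. Keeping the ring B phenol and the primary alcohol silylated until the end keeps the quinone-methide pathway of the C2–O1 bond closed in every earlier step. The gain is that all late chemistry runs on a neutral bis-silyl ether. The demand is that one buffered desilylation releases both hydroxyls without touching the allylic alcohol.

**29 to 28 to 26 and 27.** The side-chain C=C bond is cut after the terminal carbon is taken back to the ester level. An (E)-alkene conjugated to ring A is the normal outcome of a stabilised phosphonate olefination of an aryl aldehyde. The three-carbon chain shrinks to a one-carbon handle on C5, which can be masked during organomagnesium chemistry. The forward steps must be E-selective and the hydride reduction strictly 1,2.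

**26 to 25 to 24 to 23.** The O–CH3 bond at C7 and the acetal C–O bonds at the C5 carbon are cut, and the C7–O bond is traced back to C7–B. Boron is chosen because an aryl-magnesium is trapped far more reliably by a borate than by an electrophilic oxygen source. In 23 both ring A substituents are present in masked, base-stable form. The oxidation and methylation must spare an aryl silyl ether, and the acetal must hydrolyse before either silyl ether does.

**23 to 18 and 19.** The O1–C7a and C7–B bonds are cut. This opens ring C, turns ring A into a benzene whose C7 and C7a carry an iodide and a sulfonate, and moves both stereocentres into an acyclic 1,3-diol monoether. The forward step needs a single free hydroxyl, a halogen–metal exchange faster than any attack at sulfur, and a ring closure faster than intermolecular capture of the aryne.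

**18 to 17 to 16.** The primary O–Si bond and the exocyclic acyl C–N bond are cut. The primary alcohol is thereby recognised as the acyl carbon of an aldol adduct, exposing a β-hydroxy carbonyl retron. The forward steps need selective silylation of the primary over the secondary benzylic hydroxyl and reductive removal of the auxiliary without retro-aldol cleavage.

**16 to 12 and 14.** The C2–C3 bond is cut. It is the only C–C bond between the two stereocentres and divides the molecule into a ring A half and a ring B half of similar size. The adduct must be syn: in the zigzag through the acyl carbon, C3, C2 and ring B, ring A and the hydroxyl are on the same side. When that oxygen is later joined to ring A with retention at C2, the acyl-derived carbon and ring B fall on opposite faces of ring C, which is the trans arrangement. The forward step needs a Z enolate, a closed transition state and the (S) auxiliary for the (2S,3S) adduct.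

**12 to 9 and 10; 14 to 13.** The N-acyl bond and the phenolic O–Si bond are cut. Both are routine, and they lead to a commercial auxiliary and a commercial aldehyde. The acylation must avoid strong bases that could attack the sulfonate or the iodide.

**9 to 7 to 6 to 4 and 5.** The acid carbon is traced back to the internal carbon of an allyl group (C=C cleavage), the acetal to the aldehyde, and the S–O bond to the phenol. An allyl group is a masked carboxymethyl group that can be placed ortho to a phenol. The oxidation must spare the iodide and the acetal C–H. Sulfonylation comes before acetalisation because the push-pull hydroxy aldehyde acetalises poorly.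

**4 to 3 to 1 and 2.** The ring A–CH2 bond (sigmatropic shift) and the O–allyl bond are cut. With iodine already on one ortho carbon and the formyl group para, the rearrangement has a single productive path, and no iodination is needed in the presence of an alkene. The C–I bond must survive the thermal step.

## Other disconnections considered

**Alternative 1:** The cut runs through the C2–aryl bond and the C3–carbonyl carbon bond, so the bicyclic core comes from the flat benzofuran A2 and ring B from the aryl iodide A3.
- Forward step: the aryl–palladium species from A3 (Pd(OAc)2, a chiral bisphosphine, Ag2CO3) would add syn across C2=C3 of A2, aryl to C2 and metal to benzylic C3. The only β-hydrogen, on C2, is then anti to palladium, so the alkyl–palladium should persist long enough to insert carbon monoxide A4 and be cleaved by methanol A5 to the cis diester A1.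
- In favour: both stereocentres and two C–C bonds would come from one catalytic, enantioselective operation on achiral partners. On convergence, and on replacing a stoichiometric auxiliary by a catalyst, this alternative is the better of the two.
- Against:
  - Intermolecular carbopalladation of a benzofuran has to outrun direct alkoxycarbonylation of the aryl–palladium under A4, which is usually faster.
  - A1 is cis and must be epimerised at C3 next to an ester, in a system that can open by β-elimination of the O1 phenoxide.
  - The C3 and C5 methyl esters must then be told apart, most simply by reducing both and re-oxidising the benzylic C5 alcohol.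
  - The benzyl ether cannot be hydrogenolysed once the side-chain alkene is present.
- Comparison: structurally it addresses the C2/C3 pair directly but leaves C3 and C5 at the same oxidation level, whereas the chosen plan keeps them distinct (silyl ether and acetal). Mechanistically it rests on a three-component relay without close intermolecular precedent, whereas each event of the chosen key step has a counterpart in known magnesium aryne chemistry. In step count it would be shorter (roughly ten to twelve steps against sixteen), a real advantage if the key step can be realised.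

**Alternative 2:** The C3–CH2OH and O1–C2 bonds are cut, leading to the 2-hydroxystilbene A7 and formaldehyde A8.
- Forward step: a confined chiral imidodiphosphorimidate Brønsted acid would activate A8. The alkene carbon next to ring A attacks it, forming the C3–C bond and placing the positive charge beside electron-rich ring B. The ring A phenol then closes O1–C2 to give the trans hydroxymethyl compound A6.
- In favour: the regiochemistry matches the electronics, and every position ortho or para to the phenol of A7 is blocked, so A8 cannot hydroxymethylate ring A. The trans product would form directly with C3 at the right oxidation level, and A7 is two or three steps from commercial aromatics. On directness and step count (about nine to ten steps) this alternative is the better of the two, and like the chosen plan it needs no epimerisation.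
- Against:
  - The enantio-determining C–C bond formation occurs at a 1,2-diaryl alkene that is large for a confined acid and deactivated by the ring A ester.
  - The long-lived benzylic cation can be intercepted by a second molecule of A8 or revert.
  - The catalyst class is established for simple aryl alkenes, not for hydroxystilbenes with internal phenol capture, and the catalyst takes several steps to make.
  - The C5 ester of A6 still needs two redox steps before olefination.
- Comparison: structurally both plans build ring C last from an acyclic precursor carrying ring A and ring B. Mechanistically the alternative sets C3 by catalyst control at a cationic stage, whereas the chosen plan sets both centres earlier in a closed transition state and then only has to preserve them. The chosen plan is longer but its stereochemical outcome is easier to predict.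

**Alternative 3:** The C2–C3 bond is cut, leading to the aryldiazoacetate A10, in which ring B is attached as a benzylic ether to the oxygen that becomes O1.
- Forward step: on Rh2(R-PTTL)4 (dirhodium tetrakis[N-phthaloyl-(R)-tert-leucinate]) the diazo nitrogen would be lost, and the carbenoid carbon should insert into the benzylic C–H bond of the ether, closing ring C to the cis ester A9.
- In favour: intramolecular C–H insertion of aryldiazoacetates into ether-activated benzylic C–H bonds with this catalyst family is an established enantioselective entry to this cis-2-aryl-2,3-dihydrobenzofuran-3-carboxylate skeleton. On precedent for the ring-forming event this alternative is the better of the two. The C5 bromide of A9 would also allow the three-carbon chain to be attached in one cross-coupling, more economical than acetal, olefination and reduction; the total would be about eleven steps.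
- Against:
  - A9 is cis and must be epimerised at C3 before ester reduction, with the same β-elimination hazard as in Alternative 1.
  - The very electron-rich benzylic position invites hydride transfer to the carbenoid, and the ether oxygen invites oxonium ylide formation with a 1,2-shift; both bypass concerted insertion.
  - A diazo compound has to be prepared and handled.
- Comparison: structurally this is the only plan that forms the bond between the two stereocentres and the ring in one step. Mechanistically its stereocontrol is catalytic and external, against auxiliary control followed by a stereochemically silent ring closure in the chosen plan. In step economy it is ahead, whereas the chosen plan avoids the cis-to-trans correction and installs O1 and the C7 oxygen function in one operation.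

Key step: step 11

**Assumptions and design notes**
- Assumption: 4-hydroxy-3-iodobenzaldehyde 1 is treated as a purchasable starting material. Carrying the iodine through the Claisen rearrangement avoids iodinating a 2-allylphenol, where iodoetherification of the alkene would compete.
- Both silyl groups are triisopropylsilyl. The aryl ether then tolerates the basic peroxide and carbonate steps, and the primary ether tolerates the acid used for acetal hydrolysis.
- The aldol has to be syn. With the (S)-benzyl oxazolidinone the (2S,3S) adduct leads to the (1S,2R) diol and, after closure with retention at the carbinol carbon, to (2S,3R)-trans.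
- The key step uses two equivalents of i-PrMgCl, the first for the hydroxyl and the second for the exchange.

## Route

Step 1
Reactants: 1 4-hydroxy-3-iodobenzaldehyde; 2 allyl bromide
Product: 3 3-iodo-4-(prop-2-en-1-yloxy)benzaldehyde
Conditions: K2CO3, acetone, reflux
Reagents that add atoms: none
Why: Williamson O-allylation of an acidic phenol (para-formyl, ortho-iodo); carbonate is a sufficient base and C-allylation is not expected.

Step 2
Reactants: 3 3-iodo-4-(prop-2-en-1-yloxy)benzaldehyde
Product: 4 4-hydroxy-3-iodo-5-(prop-2-en-1-yl)benzaldehyde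
Conditions: PhNEt2, 195 °C, sealed tube
Reagents that add atoms: none
Why: Aromatic Claisen rearrangement; the [3,3] shift to the only free ortho carbon is followed by tautomerisation, while shift to the iodine-bearing carbon gives a non-enolisable dienone that can only revert and the para position is blocked.

Step 3
Reactants: 4 4-hydroxy-3-iodo-5-(prop-2-en-1-yl)benzaldehyde; 5 4-chlorobenzenesulfonyl chloride
Product: 6 4-formyl-2-iodo-6-(prop-2-en-1-yl)phenyl 4-chlorobenzenesulfonate
Conditions: Et3N, DMAP (cat.), CH2Cl2, 0 °C → rt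
Reagents that add atoms: none
Why: Sulfonylation of a hindered but acidic phenol under nucleophilic catalysis; it installs the ortho-iodo aryl sulfonate pair needed for aryne generation and removes the push-pull deactivation of the aldehyde before acetalisation.

Step 4
Reactants: 6 4-formyl-2-iodo-6-(prop-2-en-1-yl)phenyl 4-chlorobenzenesulfonate
Product: 7 4-(1,3-dioxolan-2-yl)-2-iodo-6-(prop-2-en-1-yl)phenyl 4-chlorobenzenesulfonate
Conditions: HOCH2CH2OH, TsOH·H2O (cat.), toluene, reflux, Dean–Stark
Reagents that add atoms: ethylene glycol, OCCO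
Why: Acid-catalysed acetalisation with azeotropic removal of water; the dioxolane masks the aldehyde against chlorite, borohydride and i-PrMgCl, and the sulfonate, iodide and terminal alkene are inert to catalytic acid.

Step 5
Reactants: 7 4-(1,3-dioxolan-2-yl)-2-iodo-6-(prop-2-en-1-yl)phenyl 4-chlorobenzenesulfonate
Product: 9 [2-{[(4-chlorophenyl)sulfonyl]oxy}-5-(1,3-dioxolan-2-yl)-3-iodophenyl]acetic acid, via arylacetaldehyde 8 (not isolated)
Conditions: O3, MeCN/H2O (9:1), 0 °C; then aq. NaClO2, 0 °C → rt; NaHSO3 quench
Reagents that add atoms: ozone, [O-][O+]=O; sodium chlorite, [Na+].[O-]Cl=O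
Why: Ozonolysis in aqueous acetonitrile gives the aldehyde directly because water intercepts the carbonyl oxide, and chlorite (Pinnick-type) oxidises it in the same flask with the H2O2 formed acting as hypochlorite scavenger. The terminal alkene should react with ozone much faster than the electron-poor arene, the C–I bond or the acetal C–H.

Step 6
Reactants: 9 [2-{[(4-chlorophenyl)sulfonyl]oxy}-5-(1,3-dioxolan-2-yl)-3-iodophenyl]acetic acid; 10 (4S)-4-benzyl-1,3-oxazolidin-2-one
Product: 12 2-{2-[(4S)-4-benzyl-2-oxo-1,3-oxazolidin-3-yl]-2-oxoethyl}-4-(1,3-dioxolan-2-yl)-6-iodophenyl 4-chlorobenzenesulfonate, via pivalic mixed anhydride 11 (not isolated)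
Conditions: t-BuCOCl, Et3N, THF, −20 °C; then LiCl, 10, −20 °C → rt
Reagents that add atoms: none
Why: Mixed-anhydride N-acylation of the oxazolidinone promoted by LiCl; attack occurs at the less hindered arylacetyl carbonyl, and the method avoids a lithiated auxiliary that could attack the sulfonate or the iodide.

Step 7
Reactants: 13 syringaldehyde (4-hydroxy-3,5-dimethoxybenzaldehyde)
Product: 14 3,5-dimethoxy-4-[(triisopropylsilyl)oxy]benzaldehyde
Conditions: i-Pr3SiCl, imidazole, DMF, rt
Reagents that add atoms: chlorotriisopropylsilane, CC(C)[Si](Cl)(C(C)C)C(C)C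
Why: Silylation of an acidic phenol; the triisopropylsilyl ether flanked by two methoxy groups should withstand the later organomagnesium, peroxide and carbonate conditions.

Step 8
Reactants: 12 2-{2-[(4S)-4-benzyl-2-oxo-1,3-oxazolidin-3-yl]-2-oxoethyl}-4-(1,3-dioxolan-2-yl)-6-iodophenyl 4-chlorobenzenesulfonate; 14 3,5-dimethoxy-4-[(triisopropylsilyl)oxy]benzaldehyde
Product: 16 2-[(2S,3S)-1-[(4S)-4-benzyl-2-oxo-1,3-oxazolidin-3-yl]-3-{3,5-dimethoxy-4-[(triisopropylsilyl)oxy]phenyl}-3-hydroxy-1-oxopropan-2-yl]-4-(1,3-dioxolan-2-yl)-6-iodophenyl 4-chlorobenzenesulfonate, via Z-dibutylboron enolate 15 (not isolated)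
Conditions: Bu2BOTf, i-Pr2NEt, CH2Cl2, 0 °C; then 14, −78 → 0 °C; pH 7 phosphate buffer, MeOH, 30% H2O2, 0 °C
Reagents that add atoms: none
Why: Boron-mediated oxazolidinone syn aldol (Evans aldol); the Z enolate 15 reacts through a chair Zimmerman–Traxler transition state with the auxiliary carbonyl turned away from the enolate oxygen, and the aldehyde approaches the face opposite the benzyl group. Both stereocentres are set here as (2S,3S), the syn arrangement that becomes trans once ring C is closed with retention at the carbinol carbon.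

Step 9
Reactants: 16 2-[(2S,3S)-1-[(4S)-4-benzyl-2-oxo-1,3-oxazolidin-3-yl]-3-{3,5-dimethoxy-4-[(triisopropylsilyl)oxy]phenyl}-3-hydroxy-1-oxopropan-2-yl]-4-(1,3-dioxolan-2-yl)-6-iodophenyl 4-chlorobenzenesulfonate
Product: 17 2-[(2R,3S)-3-{3,5-dimethoxy-4-[(triisopropylsilyl)oxy]phenyl}-1,3-dihydroxypropan-2-yl]-4-(1,3-dioxolan-2-yl)-6-iodophenyl 4-chlorobenzenesulfonate
Conditions: LiBH4, MeOH (1.1 equiv), THF, 0 °C
Reagents that add atoms: none
Why: Reductive cleavage of the N-acyl oxazolidinone at the lithium-activated exocyclic carbonyl; aryl sulfonate, aryl iodide, acetal and silyl ether are inert to borohydride at 0 °C. The stereocentres are not touched, and the descriptor at the methine carbon changes only because the substituent priorities change.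

Step 10
Reactants: 17 2-[(2R,3S)-3-{3,5-dimethoxy-4-[(triisopropylsilyl)oxy]phenyl}-1,3-dihydroxypropan-2-yl]-4-(1,3-dioxolan-2-yl)-6-iodophenyl 4-chlorobenzenesulfonate
Product: 18 2-[(2R,3S)-3-{3,5-dimethoxy-4-[(triisopropylsilyl)oxy]phenyl}-3-hydroxy-1-[(triisopropylsilyl)oxy]propan-2-yl]-4-(1,3-dioxolan-2-yl)-6-iodophenyl 4-chlorobenzenesulfonate
Conditions: i-Pr3SiCl, imidazole, DMF, 0 °C → rt
Reagents that add atoms: chlorotriisopropylsilane, CC(C)[Si](Cl)(C(C)C)C(C)C
Why: Steric differentiation of a primary from a crowded secondary benzylic hydroxyl by a bulky silyl chloride; the secondary hydroxyl stays free as the only nucleophile for the ring closure, and a free primary hydroxyl would otherwise compete by its own five-membered closure.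

Step 11
Reactants: 18 2-[(2R,3S)-3-{3,5-dimethoxy-4-[(triisopropylsilyl)oxy]phenyl}-3-hydroxy-1-[(triisopropylsilyl)oxy]propan-2-yl]-4-(1,3-dioxolan-2-yl)-6-iodophenyl 4-chlorobenzenesulfonate; 19 2-isopropoxy-4,4,5,5-tetramethyl-1,3,2-dioxaborolane
Product: 23 2-[(2S,3R)-2-{3,5-dimethoxy-4-[(triisopropylsilyl)oxy]phenyl}-5-(1,3-dioxolan-2-yl)-3-{[(triisopropylsilyl)oxy]methyl}-2,3-dihydro-1-benzofuran-7-yl]-4,4,5,5-tetramethyl-1,3,2-dioxaborolane, via magnesiated sulfonate 20 (not isolated), via aryne alkoxide 21 (not isolated), via C7 aryl-magnesium 22 (not isolated)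
Conditions: i-PrMgCl (2.1 equiv), THF (0.05 M), −78 °C, 1 h; −78 → 20 °C; then 19, 0 → 20 °C; aq. NH4Cl
Reagents that add atoms: none
Why: The first equivalent of i-PrMgCl turns the C2 hydroxyl into its chloromagnesium alkoxide and the second performs iodine–magnesium exchange at C7 at −78 °C, giving 20 with the metal ortho to the sulfonate. On warming, 4-chlorobenzenesulfonate is expelled from C7a and the C7–C7a aryne 21 forms. The alkoxide oxygen, three bonds from C3a, then adds to C7a in a 5-exo-dig closure that makes O1–C7a and ring C and leaves the C7 aryl-magnesium 22, which 19 converts into the pinacol boronate (C7–B). The closest known reaction type is aryne generation from 2-iodoaryl arenesulfonates by halogen–magnesium exchange followed by addition of a magnesium thiolate or amide and electrophilic quench of the new aryl-magnesium; ring closure of tethered alkoxides onto arynes is itself a classical process, and only their combination with a borate quench in one flask is new to this substrate. Regiochemistry is enforced by the tether, since attack at C7 would require a meta-bridged ring, so magnesium and then boron can only end up on C7. No stereocentre is created: C2 and C3 come unchanged from the aldol, the C2–O bond is never broken, and the trans relationship follows directly from the syn adduct. Chemoselectivity should be secured by the substrate, because the only acidic proton is removed deliberately, all other hydroxyls are silyl ethers, the aldehyde is an acetal, and the exchange is expected to be complete at −78 °C before elimination starts, leaving no i-PrMgCl to add to the aryne.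

Step 12
Reactants: 23 2-[(2S,3R)-2-{3,5-dimethoxy-4-[(triisopropylsilyl)oxy]phenyl}-5-(1,3-dioxolan-2-yl)-3-{[(triisopropylsilyl)oxy]methyl}-2,3-dihydro-1-benzofuran-7-yl]-4,4,5,5-tetramethyl-1,3,2-dioxaborolane
Product: 24 (2S,3R)-2-{3,5-dimethoxy-4-[(triisopropylsilyl)oxy]phenyl}-5-(1,3-dioxolan-2-yl)-3-{[(triisopropylsilyl)oxy]methyl}-2,3-dihydro-1-benzofuran-7-ol
Conditions: 30% H2O2, NaHCO3, THF/H2O, 0 °C → rt
Reagents that add atoms: hydrogen peroxide, OO
Why: Oxidation of an aryl boronate: hydroperoxide adds to boron, the aryl group migrates from boron to oxygen at the same carbon, and hydrolysis releases the phenol. The bicarbonate buffer keeps the medium too mild to cleave the aryl silyl ether.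

Step 13
Reactants: 24 (2S,3R)-2-{3,5-dimethoxy-4-[(triisopropylsilyl)oxy]phenyl}-5-(1,3-dioxolan-2-yl)-3-{[(triisopropylsilyl)oxy]methyl}-2,3-dihydro-1-benzofuran-7-ol
Product: 26 (2S,3R)-2-{3,5-dimethoxy-4-[(triisopropylsilyl)oxy]phenyl}-7-methoxy-3-{[(triisopropylsilyl)oxy]methyl}-2,3-dihydro-1-benzofuran-5-carbaldehyde, via methyl ether acetal 25 (not isolated)
Conditions: MeI, K2CO3, acetone, 40 °C; then 2 M HCl, THF, rt
Reagents that add atoms: iodomethane, CI; water, O
Why: Williamson O-methylation of the only free phenol, then acid hydrolysis of the aryl dioxolane in the same flask; the acetal carbon is now para to the donor O1 and should hydrolyse quickly, while both triisopropylsilyl ethers resist dilute acid at room temperature.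

Step 14
Reactants: 26 (2S,3R)-2-{3,5-dimethoxy-4-[(triisopropylsilyl)oxy]phenyl}-7-methoxy-3-{[(triisopropylsilyl)oxy]methyl}-2,3-dihydro-1-benzofuran-5-carbaldehyde; 27 triethyl phosphonoacetate
Product: 28 ethyl (2E)-3-[(2S,3R)-2-{3,5-dimethoxy-4-[(triisopropylsilyl)oxy]phenyl}-7-methoxy-3-{[(triisopropylsilyl)oxy]methyl}-2,3-dihydro-1-benzofuran-5-yl]prop-2-enoate
Conditions: NaH, THF, 0 °C → rt
Reagents that add atoms: none
Why: Horner–Wadsworth–Emmons olefination with a stabilised phosphonate anion; reversible addition and the preferred elimination give the E enoate, and the aldehyde has no α-hydrogen.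

Step 15
Reactants: 28 ethyl (2E)-3-[(2S,3R)-2-{3,5-dimethoxy-4-[(triisopropylsilyl)oxy]phenyl}-7-methoxy-3-{[(triisopropylsilyl)oxy]methyl}-2,3-dihydro-1-benzofuran-5-yl]prop-2-enoate
Product: 29 (2E)-3-[(2S,3R)-2-{3,5-dimethoxy-4-[(triisopropylsilyl)oxy]phenyl}-7-methoxy-3-{[(triisopropylsilyl)oxy]methyl}-2,3-dihydro-1-benzofuran-5-yl]prop-2-en-1-ol
Conditions: i-Bu2AlH (2.5 equiv), CH2Cl2, −78 °C; aq. KNaC4H4O6 (potassium sodium tartrate)
Reagents that add atoms: none
Why: 1,2-Reduction of a conjugated ester to the allylic alcohol by an electrophilic aluminium hydride at low temperature; conjugate reduction is not expected and the silyl ethers are inert.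

Step 16
Reactants: 29 (2E)-3-[(2S,3R)-2-{3,5-dimethoxy-4-[(triisopropylsilyl)oxy]phenyl}-7-methoxy-3-{[(triisopropylsilyl)oxy]methyl}-2,3-dihydro-1-benzofuran-5-yl]prop-2-en-1-ol
Product: 30 4-[(2S,3R)-3-(hydroxymethyl)-5-[(1E)-3-hydroxyprop-1-en-1-yl]-7-methoxy-2,3-dihydro-1-benzofuran-2-yl]-2,6-dimethoxyphenol
Conditions: Bu4NF, AcOH, THF, 0 °C → rt
Reagents that add atoms: none
Why: Fluoride cleavage of both Si–O bonds, driven by the Si–F bond; acetic acid buffers the liberated phenoxide so that the C2–O1 bond is not opened through a quinone methide and C2 and C3 stay as set.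

## Compound list

1 | 4-hydroxy-3-iodobenzaldehyde | O=Cc1ccc(O)c(I)c1 | starting material
2 | allyl bromide (3-bromoprop-1-ene) | C=CCBr | starting material
3 | 3-iodo-4-(prop-2-en-1-yloxy)benzaldehyde | O=Cc1ccc(OCC=C)c(I)c1 | intermediate
4 | 4-hydroxy-3-iodo-5-(prop-2-en-1-yl)benzaldehyde | O=Cc1cc(I)c(O)c(CC=C)c1 | intermediate
5 | 4-chlorobenzenesulfonyl chloride | O=S(=O)(Cl)c1ccc(Cl)cc1 | starting material
6 | 4-formyl-2-iodo-6-(prop-2-en-1-yl)phenyl 4-chlorobenzenesulfonate | O=Cc1cc(I)c(OS(=O)(=O)c2ccc(Cl)cc2)c(CC=C)c1 | intermediate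
7 | 4-(1,3-dioxolan-2-yl)-2-iodo-6-(prop-2-en-1-yl)phenyl 4-chlorobenzenesulfonate | C=CCc1cc(C2OCCO2)cc(I)c1OS(=O)(=O)c1ccc(Cl)cc1 | intermediate
8 | 4-(1,3-dioxolan-2-yl)-2-iodo-6-(2-oxoethyl)phenyl 4-chlorobenzenesulfonate | O=CCc1cc(C2OCCO2)cc(I)c1OS(=O)(=O)c1ccc(Cl)cc1 | intermediate (not isolated)
9 | [2-{[(4-chlorophenyl)sulfonyl]oxy}-5-(1,3-dioxolan-2-yl)-3-iodophenyl]acetic acid | OC(=O)Cc1cc(C2OCCO2)cc(I)c1OS(=O)(=O)c1ccc(Cl)cc1 | intermediate
10 | (4S)-4-benzyl-1,3-oxazolidin-2-one | O=C1N[C@@H](Cc2ccccc2)CO1 | starting material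
11 | mixed anhydride of 9 with pivalic acid | CC(C)(C)C(=O)OC(=O)Cc1cc(C2OCCO2)cc(I)c1OS(=O)(=O)c1ccc(Cl)cc1 | intermediate (not isolated)
12 | 2-{2-[(4S)-4-benzyl-2-oxo-1,3-oxazolidin-3-yl]-2-oxoethyl}-4-(1,3-dioxolan-2-yl)-6-iodophenyl 4-chlorobenzenesulfonate | O=C(Cc1cc(C2OCCO2)cc(I)c1OS(=O)(=O)c1ccc(Cl)cc1)N1[C@@H](Cc2ccccc2)COC1=O | intermediate
13 | syringaldehyde (4-hydroxy-3,5-dimethoxybenzaldehyde) | COc1cc(C=O)cc(OC)c1O | starting material
14 | 3,5-dimethoxy-4-[(triisopropylsilyl)oxy]benzaldehyde | COc1cc(C=O)cc(OC)c1O[Si](C(C)C)(C(C)C)C(C)C | intermediate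
15 | (Z)-dibutylboron enolate of 12 | CCCCB(CCCC)O/C(=C\c1cc(C2OCCO2)cc(I)c1OS(=O)(=O)c1ccc(Cl)cc1)N1[C@@H](Cc2ccccc2)COC1=O | intermediate (not isolated)
16 | 2-[(2S,3S)-1-[(4S)-4-benzyl-2-oxo-1,3-oxazolidin-3-yl]-3-{3,5-dimethoxy-4-[(triisopropylsilyl)oxy]phenyl}-3-hydroxy-1-oxopropan-2-yl]-4-(1,3-dioxolan-2-yl)-6-iodophenyl 4-chlorobenzenesulfonate (syn aldol adduct) | COc1cc([C@@H](O)[C@@H](C(=O)N2[C@@H](Cc3ccccc3)COC2=O)c2cc(C3OCCO3)cc(I)c2OS(=O)(=O)c2ccc(Cl)cc2)cc(OC)c1O[Si](C(C)C)(C(C)C)C(C)C | intermediate
17 | 2-[(2R,3S)-3-{3,5-dimethoxy-4-[(triisopropylsilyl)oxy]phenyl}-1,3-dihydroxypropan-2-yl]-4-(1,3-dioxolan-2-yl)-6-iodophenyl 4-chlorobenzenesulfonate | COc1cc([C@@H](O)[C@@H](CO)c2cc(C3OCCO3)cc(I)c2OS(=O)(=O)c2ccc(Cl)cc2)cc(OC)c1O[Si](C(C)C)(C(C)C)C(C)C | intermediate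
18 | 2-[(2R,3S)-3-{3,5-dimethoxy-4-[(triisopropylsilyl)oxy]phenyl}-3-hydroxy-1-[(triisopropylsilyl)oxy]propan-2-yl]-4-(1,3-dioxolan-2-yl)-6-iodophenyl 4-chlorobenzenesulfonate (key-step precursor) | COc1cc([C@@H](O)[C@@H](CO[Si](C(C)C)(C(C)C)C(C)C)c2cc(C3OCCO3)cc(I)c2OS(=O)(=O)c2ccc(Cl)cc2)cc(OC)c1O[Si](C(C)C)(C(C)C)C(C)C | intermediate
19 | 2-isopropoxy-4,4,5,5-tetramethyl-1,3,2-dioxaborolane | CC(C)OB1OC(C)(C)C(C)(C)O1 | starting material
20 | chloromagnesium alkoxide of 18 carrying MgCl in place of iodine at C7 | COc1cc([C@@H](O[Mg]Cl)[C@@H](CO[Si](C(C)C)(C(C)C)C(C)C)c2cc(C3OCCO3)cc([Mg]Cl)c2OS(=O)(=O)c2ccc(Cl)cc2)cc(OC)c1O[Si](C(C)C)(C(C)C)C(C)C | intermediate (not isolated)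
21 | C7–C7a aryne bearing the tethered chloromagnesium alkoxide | COc1cc([C@@H](O[Mg]Cl)[C@@H](CO[Si](C(C)C)(C(C)C)C(C)C)C2=CC(C3OCCO3)=CC#C2)cc(OC)c1O[Si](C(C)C)(C(C)C)C(C)C | intermediate (not isolated)
22 | [(2S,3R)-2-{3,5-dimethoxy-4-[(triisopropylsilyl)oxy]phenyl}-5-(1,3-dioxolan-2-yl)-3-{[(triisopropylsilyl)oxy]methyl}-2,3-dihydro-1-benzofuran-7-yl]magnesium chloride | COc1cc([C@H]2Oc3c([Mg]Cl)cc(C4OCCO4)cc3[C@@H]2CO[Si](C(C)C)(C(C)C)C(C)C)cc(OC)c1O[Si](C(C)C)(C(C)C)C(C)C | intermediate (not isolated)
23 | 2-[(2S,3R)-2-{3,5-dimethoxy-4-[(triisopropylsilyl)oxy]phenyl}-5-(1,3-dioxolan-2-yl)-3-{[(triisopropylsilyl)oxy]methyl}-2,3-dihydro-1-benzofuran-7-yl]-4,4,5,5-tetramethyl-1,3,2-dioxaborolane (key-step product) | COc1cc([C@H]2Oc3c(B4OC(C)(C)C(C)(C)O4)cc(C4OCCO4)cc3[C@@H]2CO[Si](C(C)C)(C(C)C)C(C)C)cc(OC)c1O[Si](C(C)C)(C(C)C)C(C)C | intermediate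
24 | (2S,3R)-2-{3,5-dimethoxy-4-[(triisopropylsilyl)oxy]phenyl}-5-(1,3-dioxolan-2-yl)-3-{[(triisopropylsilyl)oxy]methyl}-2,3-dihydro-1-benzofuran-7-ol | COc1cc([C@H]2Oc3c(O)cc(C4OCCO4)cc3[C@@H]2CO[Si](C(C)C)(C(C)C)C(C)C)cc(OC)c1O[Si](C(C)C)(C(C)C)C(C)C | intermediate
25 | (2S,3R)-2-{3,5-dimethoxy-4-[(triisopropylsilyl)oxy]phenyl}-5-(1,3-dioxolan-2-yl)-7-methoxy-3-{[(triisopropylsilyl)oxy]methyl}-2,3-dihydro-1-benzofuran | COc1cc([C@H]2Oc3c(OC)cc(C4OCCO4)cc3[C@@H]2CO[Si](C(C)C)(C(C)C)C(C)C)cc(OC)c1O[Si](C(C)C)(C(C)C)C(C)C | intermediate (not isolated)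
26 | (2S,3R)-2-{3,5-dimethoxy-4-[(triisopropylsilyl)oxy]phenyl}-7-methoxy-3-{[(triisopropylsilyl)oxy]methyl}-2,3-dihydro-1-benzofuran-5-carbaldehyde | COc1cc([C@H]2Oc3c(OC)cc(C=O)cc3[C@@H]2CO[Si](C(C)C)(C(C)C)C(C)C)cc(OC)c1O[Si](C(C)C)(C(C)C)C(C)C | intermediate
27 | triethyl phosphonoacetate | CCOC(=O)CP(=O)(OCC)OCC | starting material
28 | ethyl (2E)-3-[(2S,3R)-2-{3,5-dimethoxy-4-[(triisopropylsilyl)oxy]phenyl}-7-methoxy-3-{[(triisopropylsilyl)oxy]methyl}-2,3-dihydro-1-benzofuran-5-yl]prop-2-enoate | COc1cc([C@H]2Oc3c(OC)cc(/C=C/C(=O)OCC)cc3[C@@H]2CO[Si](C(C)C)(C(C)C)C(C)C)cc(OC)c1O[Si](C(C)C)(C(C)C)C(C)C | intermediate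
29 | (2E)-3-[(2S,3R)-2-{3,5-dimethoxy-4-[(triisopropylsilyl)oxy]phenyl}-7-methoxy-3-{[(triisopropylsilyl)oxy]methyl}-2,3-dihydro-1-benzofuran-5-yl]prop-2-en-1-ol | COc1cc([C@H]2Oc3c(OC)cc(/C=C/CO)cc3[C@@H]2CO[Si](C(C)C)(C(C)C)C(C)C)cc(OC)c1O[Si](C(C)C)(C(C)C)C(C)C | intermediate
30 | 4-[(2S,3R)-3-(hydroxymethyl)-5-[(1E)-3-hydroxyprop-1-en-1-yl]-7-methoxy-2,3-dihydro-1-benzofuran-2-yl]-2,6-dimethoxyphenol | COc1cc([C@H]2Oc3c(OC)cc(/C=C/CO)cc3[C@@H]2CO)cc(OC)c1O | target

## Step count and least certain steps

Total step count: 16. Longest linear sequence: 15 steps (from 1 to 30 through steps 1–6 and 8–16); step 7 is the single branch step that prepares 14.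

**Step 11 (key step).**
- Risk: ring closure by the aggregated, weakly nucleophilic magnesium alkoxide may be too slow. The aryne would then be consumed intermolecularly by another aryl-magnesium or by residual i-PrMgCl. Transfer of the sulfonyl group from the phenolic oxygen to the alkoxide before the exchange is complete is a second possible leak.
- Fallback, from 18 back to 23: the ring is closed at the other end (O1–C2 by benzylic substitution) and boron is introduced by catalysis.
  - KOH in MeOH/THF/H2O at 50 °C should cleave the aryl sulfonate and, unavoidably, the phenolic silyl ether. This gives 2-[(2R,3S)-3-hydroxy-3-(4-hydroxy-3,5-dimethoxyphenyl)-1-[(triisopropylsilyl)oxy]propan-2-yl]-4-(1,3-dioxolan-2-yl)-6-iodophenol F1.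
  - Catalytic TsOH in dry CH2Cl2 over 4 Å sieves at 0 °C should ionise the electron-rich benzylic carbinol, and the C7a phenol should capture it under trans control with C3 unchanged. This gives 4-[(2S,3R)-5-(1,3-dioxolan-2-yl)-7-iodo-3-{[(triisopropylsilyl)oxy]methyl}-2,3-dihydro-1-benzofuran-2-yl]-2,6-dimethoxyphenol F2.
  - Resilylation (i-Pr3SiCl, imidazole, DMF) gives {4-[(2S,3R)-5-(1,3-dioxolan-2-yl)-7-iodo-3-{[(triisopropylsilyl)oxy]methyl}-2,3-dihydro-1-benzofuran-2-yl]-2,6-dimethoxyphenoxy}triisopropylsilane F3.
  - Miyaura borylation (PdCl2(dppf), bis(pinacolato)diboron, KOAc, dioxane, 80 °C) returns 23.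

**Step 8.**
- Risk: conversion or facial and syn/anti selectivity may be insufficient. The ortho-sulfonyloxy aryl group crowds the boron enolate, the electron-rich aldehyde is a weak electrophile, and the boron triflate could activate the acetal.
- Fallback, from 9 back to 17: a more reactive chlorotitanium enolate on a different auxiliary.
  - 9 is coupled (EDC·HCl, DMAP, CH2Cl2) with (4S)-4-benzyl-1,3-thiazolidine-2-thione F4 to give 2-{2-[(4S)-4-benzyl-2-thioxo-1,3-thiazolidin-3-yl]-2-oxoethyl}-4-(1,3-dioxolan-2-yl)-6-iodophenyl 4-chlorobenzenesulfonate F5.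
  - TiCl4, i-Pr2NEt and N-methylpyrrolidinone in CH2Cl2 at −78 → 0 °C with 14 should give the same syn sense, in 2-[(2S,3S)-1-[(4S)-4-benzyl-2-thioxo-1,3-thiazolidin-3-yl]-3-{3,5-dimethoxy-4-[(triisopropylsilyl)oxy]phenyl}-3-hydroxy-1-oxopropan-2-yl]-4-(1,3-dioxolan-2-yl)-6-iodophenyl 4-chlorobenzenesulfonate F6.
  - NaBH4 in THF/EtOH at 0 °C removes this auxiliary under very mild conditions and gives 17.

**Step 9.**
- Risk: retro-aldol fragmentation of the lithium aldolate, and hydride attack at the ring carbonyl of the auxiliary (endocyclic opening), because the α-aryl acyl group is hindered and the aldehyde fragment is a stabilised leaving partner.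
- Fallback, from 16 back to 17: hydrolytic removal followed by electrophilic reduction.
  - LiOH/H2O2 in THF/H2O at 0 °C should cleave the exocyclic carbonyl selectively to (2S,3S)-2-[2-{[(4-chlorophenyl)sulfonyl]oxy}-5-(1,3-dioxolan-2-yl)-3-iodophenyl]-3-{3,5-dimethoxy-4-[(triisopropylsilyl)oxy]phenyl}-3-hydroxypropanoic acid F7.
  - BH3·SMe2 in THF at 0 °C → rt reduces the carboxylic acid chemoselectively to 17.

**Step 5.**
- Risk: over-oxidation once the alkene is consumed (ozone insertion into the acetal C–H or oxidation at iodine), and acid-promoted loss of the acetal during the chlorite stage.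
- Fallback, from 7 back to 8: osmylation and glycol cleavage in place of ozone.
  - OsO4 (cat.) with N-methylmorpholine N-oxide in acetone/H2O gives 2-(2,3-dihydroxypropyl)-4-(1,3-dioxolan-2-yl)-6-iodophenyl 4-chlorobenzenesulfonate F8 (mixture of enantiomers at the carbinol carbon).
  - NaIO4 in THF/H2O at pH 7 cleaves F8 to 8, which is oxidised to 9 with NaClO2, NaH2PO4 and 2-methylbut-2-ene in t-BuOH/H2O.

## Further compounds

F1 | step 11 | 2-[(2R,3S)-3-hydroxy-3-(4-hydroxy-3,5-dimethoxyphenyl)-1-[(triisopropylsilyl)oxy]propan-2-yl]-4-(1,3-dioxolan-2-yl)-6-iodophenol | COc1cc([C@@H](O)[C@@H](CO[Si](C(C)C)(C(C)C)C(C)C)c2cc(C3OCCO3)cc(I)c2O)cc(OC)c1O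
F2 | step 11 | 4-[(2S,3R)-5-(1,3-dioxolan-2-yl)-7-iodo-3-{[(triisopropylsilyl)oxy]methyl}-2,3-dihydro-1-benzofuran-2-yl]-2,6-dimethoxyphenol | COc1cc([C@H]2Oc3c(I)cc(C4OCCO4)cc3[C@@H]2CO[Si](C(C)C)(C(C)C)C(C)C)cc(OC)c1O
F3 | step 11 | {4-[(2S,3R)-5-(1,3-dioxolan-2-yl)-7-iodo-3-{[(triisopropylsilyl)oxy]methyl}-2,3-dihydro-1-benzofuran-2-yl]-2,6-dimethoxyphenoxy}triisopropylsilane | COc1cc([C@H]2Oc3c(I)cc(C4OCCO4)cc3[C@@H]2CO[Si](C(C)C)(C(C)C)C(C)C)cc(OC)c1O[Si](C(C)C)(C(C)C)C(C)C
F4 | step 8 | (4S)-4-benzyl-1,3-thiazolidine-2-thione | S=C1N[C@@H](Cc2ccccc2)CS1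
F5 | step 8 | 2-{2-[(4S)-4-benzyl-2-thioxo-1,3-thiazolidin-3-yl]-2-oxoethyl}-4-(1,3-dioxolan-2-yl)-6-iodophenyl 4-chlorobenzenesulfonate | O=C(Cc1cc(C2OCCO2)cc(I)c1OS(=O)(=O)c1ccc(Cl)cc1)N1[C@@H](Cc2ccccc2)CSC1=S
F6 | step 8 | 2-[(2S,3S)-1-[(4S)-4-benzyl-2-thioxo-1,3-thiazolidin-3-yl]-3-{3,5-dimethoxy-4-[(triisopropylsilyl)oxy]phenyl}-3-hydroxy-1-oxopropan-2-yl]-4-(1,3-dioxolan-2-yl)-6-iodophenyl 4-chlorobenzenesulfonate | COc1cc([C@@H](O)[C@@H](C(=O)N2[C@@H](Cc3ccccc3)CSC2=S)c2cc(C3OCCO3)cc(I)c2OS(=O)(=O)c2ccc(Cl)cc2)cc(OC)c1O[Si](C(C)C)(C(C)C)C(C)C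
F7 | step 9 | (2S,3S)-2-[2-{[(4-chlorophenyl)sulfonyl]oxy}-5-(1,3-dioxolan-2-yl)-3-iodophenyl]-3-{3,5-dimethoxy-4-[(triisopropylsilyl)oxy]phenyl}-3-hydroxypropanoic acid | COc1cc([C@@H](O)[C@@H](C(=O)O)c2cc(C3OCCO3)cc(I)c2OS(=O)(=O)c2ccc(Cl)cc2)cc(OC)c1O[Si](C(C)C)(C(C)C)C(C)C
F8 | step 5 | 2-(2,3-dihydroxypropyl)-4-(1,3-dioxolan-2-yl)-6-iodophenyl 4-chlorobenzenesulfonate | OCC(O)Cc1cc(C2OCCO2)cc(I)c1OS(=O)(=O)c1ccc(Cl)cc1
A1 | alternative 1 | dimethyl (2S,3R)-2-[4-(benzyloxy)-3,5-dimethoxyphenyl]-7-methoxy-2,3-dihydro-1-benzofuran-3,5-dicarboxylate (cis) | COc1cc([C@H]2Oc3c(OC)cc(C(=O)OC)cc3[C@H]2C(=O)OC)cc(OC)c1OCc1ccccc1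
A2 | alternative 1 | methyl 7-methoxy-1-benzofuran-5-carboxylate | COC(=O)c1cc(OC)c2occc2c1
A3 | alternative 1 | 2-(benzyloxy)-5-iodo-1,3-dimethoxybenzene | COc1cc(I)cc(OC)c1OCc1ccccc1
A4 | alternative 1 | carbon monoxide | [C-]#[O+]
A5 | alternative 1 | methanol | CO
A6 | alternative 2 | methyl (2S,3R)-2-{3,5-dimethoxy-4-[(triisopropylsilyl)oxy]phenyl}-3-(hydroxymethyl)-7-methoxy-2,3-dihydro-1-benzofuran-5-carboxylate (trans) | COc1cc([C@H]2Oc3c(OC)cc(C(=O)OC)cc3[C@@H]2CO)cc(OC)c1O[Si](C(C)C)(C(C)C)C(C)C
A7 | alternative 2 | methyl 3-[(E)-2-{3,5-dimethoxy-4-[(triisopropylsilyl)oxy]phenyl}ethenyl]-4-hydroxy-5-methoxybenzoate | COC(=O)c1cc(OC)c(O)c(/C=C/c2cc(OC)c(O[Si](C(C)C)(C(C)C)C(C)C)c(OC)c2)c1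
A8 | alternative 2 | formaldehyde | C=O
A9 | alternative 3 | methyl (2S,3R)-5-bromo-2-{4-[(tert-butyldimethylsilyl)oxy]-3,5-dimethoxyphenyl}-7-methoxy-2,3-dihydro-1-benzofuran-3-carboxylate (cis) | COc1cc([C@H]2Oc3c(OC)cc(Br)cc3[C@H]2C(=O)OC)cc(OC)c1O[Si](C)(C)C(C)(C)C
A10 | alternative 3 | methyl 2-[5-bromo-2-({4-[(tert-butyldimethylsilyl)oxy]-3,5-dimethoxyphenyl}methoxy)-3-methoxyphenyl]-2-diazoacetate | COC(=O)C(=[N+]=[N-])c1cc(Br)cc(OC)c1OCc1cc(OC)c(O[Si](C)(C)C(C)(C)C)c(OC)c1
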